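In a one-step world, irreversible and first order in substrate and in catalyst, ochre's 17.8% at 15.0 d reckons to 99.0% for grey, at 23.3 times ochre's loading. Grey reads 26.0% at that time.

common to all: substrate 0.25 M
- ochre: free catalyst 0.12 mol%; run made earlier
- grey: free catalyst 2.8 mol%; run made earlier
- ash: free catalyst 0.1 mol%; time 20 d
- maple: free catalyst 0.3 mol%; time 20 d
- larch: free catalyst 0.8 mol%; time 20 d
- elm: free catalyst 2.5 mol%; time 20 d

- ochre (time / d: target / %): 1.04: 1.7; 1.67: 3.4; 3.00: 4.4; 5.00: 7.0; 8.00: 11.7; 15.0: 17.8
- grey (time / d: target / %): 2.50: 12.9; 5.00: 17.4; 8.00: 20.7; 10.0: 19.7; 12.0: 23.7; 15.0: 26.0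

(readings scatter by 1 percentage point)

- "hardly changes" means that all values lie within two and a half points (for a concentration: within two and a half percent of the largest)

* amount of target at the end, in percent of the substrate charged for ash, maple, larch, elm, in this order
* how that number moves from the first to the last of them (rises all the way / falls all the way / falls, then rises / hardly changes / rises, then falls)

The gap between the runs is 10 percentage points at 5.00 d and 8.2 points at 15.0 d, so within the scatter it does not grow. I therefore split target into two amounts. The large one is ochre's drift, which I carry straight on to 20 d: 23.7%. The small one is the gap, and I reckon it as a correction. My catalyst share is the gap divided by that drift, 34.6%. Ash lies near ochre's loading and elm near grey's, so my row climbs from about 23.7% to about 31.9%.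

The forecast differs: 20%, 28%, 30%, 28%, so rises, then falls. Its ground: “Low loading is limited by rate and high loading by catalyst death, so there is a shallow maximum.”

The row rises all the way: 22.0%, 23.1%, 24.7%, 27.7%.

    substrate + free catalyst ⇌ target + free catalyst, rate k1*[substrate]*[free catalyst] forward; the back reaction follows from the equilibrium constant (K = 17.9, k = 0.00187 L mol⁻¹ s⁻¹)
    2 free catalyst → spent catalyst (k = 0.00209 L mol⁻¹ s⁻¹)
    isomer of the product ⇌ substrate (k = 3.43 × 10⁻⁶ s⁻¹)
    target ⇌ isomer of the product (K = 1.39, k = 2.50 × 10⁻⁷ s⁻¹)
    free catalyst ⇌ dormant form (K = 0.480, k = 5.11 × 10⁻⁵ s⁻¹)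

In ash at 20.0 d, isomer of the product holds 75.0% and substrate 3.01%, and the step from isomer of the product to target carries no catalyst, an uncatalysed background. Ash's 22.0% raised by the share of 34.6% makes 29.6%, and elm holds 27.7%.

(The runs were generated by integration with made-up constants; the scatter is artificial.)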